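**Retrosynthetic overview**
1. The target is cut into three bought pieces: 3-bromopropanoic acid (1) and 2-phenylethanol (2), which are joined to bromo ester 3, plus 1-bromodocosane (4).
2. Key disconnection: C3–C4 of the acyl chain. Zinc homoenolate 5 (the propanoate beta-carbanion, made from 3, with the 2-phenylethyl ester already in place) couples with the docosyl electrophile 4 to give target 6 directly (C3 + C22 = C25).
3. Both carbons joined are electrophilic by nature (the beta-carbon of a beta-bromo ester and C1 of an alkyl bromide). Zinc insertion reverses the polarity of the first.
4. Second disconnection: the ester C–O bond of 3, giving 1 + 2.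
5. No ring is formed, since the phenyl ring comes with 2. Forward order: C–O bond first, C3–C4 bond last.

Assumption: the target SMILES has no stereocentre and no stereogenic double bond, so it is one achiral compound and no step needs stereocontrol.

**Route**

Step 1
Reactants: 1 3-bromopropanoic acid (1.1 equiv); 2 2-phenylethanol (1.0 equiv)
Product: 3 2-phenylethyl 3-bromopropanoate
Conditions: p-TsOH·H2O (5 mol %), toluene, reflux, Dean–Stark trap, 6 h; brief cold aq NaHCO3 wash
Reagents that add atoms: none
Why: Fischer esterification, an acid-catalysed acyl substitution pulled to completion by azeotropic removal of water, and the base-free medium keeps the beta-bromide from E1cB loss of HBr; no stereocentre is formed.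

Step 2
Reactants: 3 2-phenylethyl 3-bromopropanoate (1.5 equiv); 4 1-bromodocosane (1.0 equiv)
Product: 6 2-phenylethyl pentacosanoate, via zinc homoenolate 5 (not isolated)
Conditions: 3, Zn dust (2.2 equiv, activated by BrCH2CH2Br 5 mol % and Me3SiCl 2 mol %), LiCl (1.5 equiv), THF, 45 °C, 6 h, cannula-filter from excess Zn; then 4, PdCl2(IPr)(3-chloropyridine) (2 mol %, IPr = 1,3-bis(2,6-diisopropylphenyl)imidazol-2-ylidene), LiBr (3 equiv), THF/NMP 2:1, 40 °C, 16 h; aq NH4Cl; SiO2 (hexane/EtOAc 97:3), recrystallise from acetone
Reagents that add atoms: zinc, [Zn] (held only in intermediate 5, absent from 6)
Why: LiCl-assisted oxidative insertion of zinc into the C–Br bond reverses the polarity of the beta-carbon and gives a carbonyl-chelated zinc homoenolate (d3 synthon) too mild to attack its own ester, and an alkyl–alkyl Negishi cross-coupling then joins it to C1 of 4, a carbon that is likewise electrophilic by nature, because LiBr/NMP open the chelate to a zincate that transmetalates to the docosyl–palladium bromide formed by oxidative addition to zerovalent palladium and the bulky carbene ligand makes reductive elimination faster than beta-hydride elimination; no stereocentre is formed.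

**Compound list**
1 | 3-bromopropanoic acid | OC(=O)CCBr | starting material
2 | 2-phenylethanol | OCCc1ccccc1 | starting material
3 | 2-phenylethyl 3-bromopropanoate | BrCCC(=O)OCCc1ccccc1 | intermediate
4 | 1-bromodocosane | CCCCCCCCCCCCCCCCCCCCCCBr | starting material
5 | bromo[3-oxo-3-(2-phenylethoxy)propyl]zinc (zinc homoenolate, not isolated) | Br[Zn]CCC(=O)OCCc1ccccc1 | intermediate
6 | 2-phenylethyl pentacosanoate | CCCCCCCCCCCCCCCCCCCCCCCCC(=O)OCCc1ccccc1 | target

**Total step count:** 2
**Longest linear sequence:** 2 (1/2 → 3 → 6)

**Steps most likely to fail**
The route has only two steps. The two separate events of step 2 are therefore ranked on their own, which gives three risks.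

Risk 1, step 2, the cross-coupling event. The chelated homoenolate may transmetalate too slowly. Alternatively, the palladium-bound 3-oxopropyl or docosyl group may undergo beta-hydride elimination, giving acrylate, docosane and 1-docosene. The fallback sets out from 3 and 4 and comes back at 6. Bromo ester 3 is treated with Et3N in CH2Cl2 at room temperature, which eliminates HBr and gives 2-phenylethyl acrylate F1 (also a catalogue chemical). F1 is warmed with NiCl2·6H2O (20 mol %), Zn dust and pyridine in THF at 60 °C to form the zerovalent nickel–olefin complex, and 4 is then added at 25–40 °C. This is a nickel-mediated reductive conjugate addition. The docosyl radical or docosylnickel species adds to the beta-carbon of F1, and the resulting enolate is protonated by the water of hydration to give 6. The same C3–C4 bond forms between the same two electrophilic carbons. The polarity reversal now sits on the docosyl carbon, and no dialkylpalladium intermediate is involved.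

Risk 2, step 2, the zinc insertion event. Possible failures are loss of HBr to the acrylate, protonation to the propanoate, or Wurtz dimerisation to the adipate. The fallback sets out from 4 and comes back at 6. The homoenolate is made by ring opening instead of by insertion. Commercial (1-ethoxycyclopropoxy)trimethylsilane and ZnCl2 (0.5 equiv) in Et2O at room temperature give bis(3-ethoxy-3-oxopropyl)zinc F2, and the volatiles are removed in vacuo. F2 is coupled with 4 under the Pd–carbene/LiBr conditions of step 2 to give ethyl pentacosanoate F3. F3 is then transesterified with 2 (Ti(OiPr)4 5 mol %, toluene, reflux, ethanol distilled off) to give 6.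

Risk 3, step 1. Possible failures are incomplete equilibrium esterification or thermal loss of HBr. The fallback sets out from 1 and comes back at 3. Acid 1 is converted by SOCl2 (cat. DMF, 50 °C) into 3-bromopropanoyl chloride F4. F4 acylates 2 irreversibly in CH2Cl2 at reflux, without any base and under a nitrogen sweep, to give 3.

**Further compounds**
F1 | step 2 | 2-phenylethyl acrylate | C=CC(=O)OCCc1ccccc1
F2 | step 2 | bis(3-ethoxy-3-oxopropyl)zinc | CCOC(=O)CC[Zn]CCC(=O)OCC
F3 | step 2 | ethyl pentacosanoate | CCCCCCCCCCCCCCCCCCCCCCCCC(=O)OCC
F4 | step 1 | 3-bromopropanoyl chloride | O=C(Cl)CCBr
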